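Per minute and per molar of reagent is the unit we reckon in, for after 20.0 min the theta run holds 22.9% of its starting material and the gamma run 66.6%, and theta was charged with more reagent.

| setting | gamma | eta | theta | north | east |
|---|---|---|---|---|---|
| starting material | 0.19 M | 0.19 M | 0.19 M | 0.19 M | 0.19 M |
| reagent | 0.35 M | 0.61 M | 1.2 M | 0.380 M | 1.10 M |
| remark | run made earlier | run made earlier | run made earlier |  |  |
| time |  |  |  | 30 min | 30 min |

| run | time / min | target / % | over-reaction product / % | starting material / % | isomer of the product / % | intermediate / % |
|---|---|---|---|---|---|---|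
| gamma | 4.00 | 1.5 | 0.3 | 89.9 | 0.7 | 8.9 |
| gamma | 8.00 | 3.7 | 0 | 85.4 | 1.5 | 13.4 |
| gamma | 12.0 | 5.1 | 0.1 | 76.1 | 2.3 | 14.7 |
| gamma | 15.0 | 6.5 | 0.7 | 72.1 | 5.2 | 15.9 |
| gamma | 20.0 | 7.7 | 1.3 | 66.6 | 10.4 | 17.1 |
| eta | 1.50 | 1.7 | 0 | 95.6 | 0 | 3.8 |
| eta | 3.00 | 1.6 | 0.3 | 87.5 | 0 | 8.4 |
| eta | 6.00 | 3.2 | 2.1 | 79.1 | 0.6 | 15.9 |
| eta | 12.0 | 5.5 | 1.9 | 65.0 | 4.1 | 23.2 |
| eta | 20.0 | 10.5 | 5.3 | 48.9 | 15.0 | 23.1 |
| theta | 1.50 | 0.5 | 0 | 90.8 | 0 | 12.1 |
| theta | 3.00 | 4.2 | 2.1 | 79.8 | 1.9 | 18.1 |
| theta | 6.00 | 4.4 | 1.7 | 63.5 | 2.5 | 27.7 |
| theta | 12.0 | 9.9 | 4.0 | 40.7 | 9.0 | 36.1 |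
| theta | 20.0 | 9.5 | 12.6 | 22.9 | 20.0 | 30.4 |

(readings scatter by 1 percentage point)



* which of these there is most of at the end, counted by the starting material in it, north (isomer of the product / over-reaction product / intermediate / starting material / target)
* which of these there is most of at the end, counted by the starting material in it, east (isomer of the product / over-reaction product / intermediate / starting material / target)
* final amount of the leader among these, as a percentage of the starting material charged, in north
* final amount of the leader among these, as a percentage of the starting material charged, in east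

We divide the natural logarithm of charged over remaining starting material by the time and by [reagent]. There are two independent ways to this number, the last reading of theta and the last reading of gamma. With [reagent] as charged:

theta: 0.0614 M⁻¹ min⁻¹
gamma: 0.0581 M⁻¹ min⁻¹

They part, gamma lying lower, and the charge is what cheats, because reagent is used as the run goes. Taking one reagent lost per starting material lost, mean [reagent] is the charge less half the loss: 0.318 M in gamma, which is 90.9% of its charge, and 1.13 M in theta, which is 94.2%. With these means:

theta: 0.0654 M⁻¹ min⁻¹
gamma: 0.0639 M⁻¹ min⁻¹

The two flasks now lie close, so we carry their mean, 0.0646 M⁻¹ min⁻¹, as the reagent constant, a pseudo-first-order rate per molar of mean [reagent]. The mean depends on the answer, so we put each result back in: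

north: 47.9%, 52.7%, 52.2%
east: 11.8%, 13.9%, 13.9%

In north more than half of the starting material stays, and everything else together holds 47.8%, so starting material leads. In east we reckon 86.1% gone downstream. Carrying on to 30 min the last slopes of theta, charged with 1.2 M of reagent against east's 1.10 M, gives isomer of the product 33.8% and over-reaction product 23.3%; theta's last reading of intermediate is 30.4%, so we name the isomer.

The forecast gives starting material at 52% in north and isomer of the product at 33% in east, in its words “so starting material leads” for north.

The flasks give starting material at 52.1% in north; east holds 14.1% of starting material and its leader is isomer of the product at 31.4%.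

    reagent + target → over-reaction product (k = 0.0790 M⁻¹ min⁻¹)
    intermediate → target (k = 0.0770 min⁻¹)
    starting material + reagent → intermediate + by-product (k = 0.0670 M⁻¹ min⁻¹)
    target ⇌ isomer of the product (K = 5.50, k = 0.160 min⁻¹)

At 1.48 times east's reagent charge, 1.63 M, isomer of the product and over-reaction product hold the same. The neighbouring flask lies above that charge, being east charged with 2.8 M of reagent. Counting its whole charge of starting material as lost, mean [reagent] is 2.70 M, and the reagent constant leaves 0.527% after 30 min. The neighbouring flask holds 0.537% of starting material, and its leader is over-reaction product at 49.8%, against 26.6% of isomer of the product.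

The numbers in the tables come from a simulation from invented constants; scatter was added.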